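The earlier runs and the new flask are calculated for an exercise, and the scatter is random.

One turn of the cycle is easy to count: L takes up D to give Q, Q takes up E to give G, and G gives X and returns L, so each X costs one D and one E.

| setting | elm | cedar | flask |
|---|---|---|---|
| E | 0.050 M | 0.050 M | 0.050 M |
| D | 0.80 equiv | 0.80 equiv | 0.800 equiv |
| L | 15 mol% | 22 mol% | 15 mol% |
| remark | the very flask that is asked about, followed so far | run made earlier |  |
| time |  |  | 40 h |

| run | time / h | X / % | E / % |
|---|---|---|---|
| elm | 0.667 | 13 | 80 |
| elm | 1.00 | 21 | 75 |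
| elm | 1.33 | 30 | 67 |
| elm | 2.50 | 51 | 47 |
| elm | 3.00 | 57 | 40 |
| elm | 5.00 | 78 | 24 |
| elm | 8.00 | 81 | 17 |
| cedar | 0.833 | 23 | 70 |
| cedar | 2.50 | 63 | 35 |
| cedar | 5.00 | 78 | 20 |
| cedar | 6.00 | 78 | 20 |
| cedar | 10.0 | 81 | 20 |
| cedar | 12.0 | 79 | 20 |
| cedar | 15.0 | 82 | 20 |

(each reading ± 2 percentage points)

- what was read earlier has a scatter of 2 percentage points, one standard deviation
- what may be going on: D + L -> Q; L <-> J; G -> L + X; E + Q -> G

1. X present at 40 h, in percent of the E charged
2. E present at 40 h, in percent of the E charged

So X can grow while [D] is above zero, and I solve that end first. D is the limiting reagent here: 80.0% of the E can find a D, and I call this share, D charged over E charged, the X ceiling. What remains is the E floor, 20.0%.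

Then the other end: elm starts quickly and by 8.00 h reads X 81%, within the scatter of 2 percentage points of the ceiling, with E at 17%. But a stop might also be lost catalyst, since L can pass to J. So I look at cedar: with 22 mol% of L against 15 mol% in elm, it ends at about the same height, X 82% at 15.0 h. I therefore commit to X at the ceiling and E at the floor by 40 h.

The forecast gives X 80% and E 20%, because “its height matches the stoichiometry”.

The flask gives X 80.0% and E 20.0%, with D at 0% of its charge at 40.0 h.

    D + L → Q (k = 380 M⁻¹ h⁻¹)
    L ⇌ J (K = 1.20, k = 0.0900 h⁻¹)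
    G → L + X (k = 3.60 h⁻¹)
    E + Q → G (k = 99.0 M⁻¹ h⁻¹)

One way for the forecast to be wrong is another D charge: at 0.750 equiv the ceiling is 75.0%, which is 5 points lower, and E has moved by 5 points there. An early stop is another: at 4.00 h this flask holds X 67.7% and E 29.9%.

The neighbour with 0.200 equiv of D has a ceiling of 20.0% and a floor of 80.0%. It gives X 20.0% and E 80.0%.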